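Numbering used: ring C1 (C=O), C2=C3, C4 (CH–OMe), C5 (CH2), C6 (quaternary); side chain C1' (carbinol), C2' (CH–CH3).
Retrosynthesis: (a) remove the C2=C3 unsaturation and the silyl group; (b) cut ring bond C4–C5 together with the C6–allyl bond in one radical cascade, which opens the ring to an acyclic enone (C5=C6 exo-methylene, C1 ketone) with a methoxy(phenylselanyl)methyl terminus at C4; (c) cut C1–C6 (alkenyl triflate plus aldehyde); (d) cut C1'–C2' (syn aldol).
Enabling feature: ring CH2 C5 is beta to the C1 ketone through quaternary C6, and C4 is an acetal-level carbon. Both are acceptor-type carbons, so they are joined through a nucleophilic alpha-methoxy radical at C4, and the alpha-keto radical left at C6 takes up the allyl group.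
Forward: syn aldol, Weinreb amide, silyl ether, methyl ketone, alkenyl triflate; union with 4-methoxy-4-(phenylselanyl)butanal and oxidation give the enone; the cascade forms the only carbocycle and the quaternary centre; dehydrogenation and desilylation finish.
Stereochemistry: C1' and C2' come from the oxazolidinone auxiliary; C4 and C6 come from C2' through allylic strain in the cascade; the selenide epimers converge through one planar radical.

Key step: step 10

Assumption: compounds 9–12 are carried as mixtures of epimers at the selenium-bearing carbon (11 also at its carbinol carbon), because both centres are erased in steps 9 and 10.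

Step 1
Reactants: 1 3,4-dimethoxybenzaldehyde; 2 (S)-4-benzyl-3-propanoyl-1,3-oxazolidin-2-one
Product: 3 (S)-4-benzyl-3-[(2S,3S)-3-(3,4-dimethoxyphenyl)-3-hydroxy-2-methylpropanoyl]-1,3-oxazolidin-2-one
Conditions: 2, Bu2BOTf, iPr2NEt, CH2Cl2, 0 °C; then 1, −78 to 0 °C; then pH 7 buffer, MeOH, H2O2
Reagents that add atoms: none
Why: Boron-mediated Evans syn-aldol reaction, in which a closed chair transition state with the aldehyde on the face away from the benzyl group should set C1' and C2' (syn) in the required absolute sense.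

Step 2
Reactants: 3 (S)-4-benzyl-3-[(2S,3S)-3-(3,4-dimethoxyphenyl)-3-hydroxy-2-methylpropanoyl]-1,3-oxazolidin-2-one
Product: 4 (2S,3S)-3-(3,4-dimethoxyphenyl)-3-hydroxy-N-methoxy-N,2-dimethylpropanamide
Conditions: MeONHMe·HCl, AlMe3, CH2Cl2, −15 to 0 °C
Reagents that add atoms: N,O-dimethylhydroxylamine hydrochloride, CNOC.Cl
Why: Aluminium amide transamination (Weinreb amide formation) is assisted by the free beta-hydroxyl, occurs at the exocyclic carbonyl and should release the auxiliary without touching either stereocentre.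

Step 3
Reactants: 4 (2S,3S)-3-(3,4-dimethoxyphenyl)-3-hydroxy-N-methoxy-N,2-dimethylpropanamide
Product: 5 (2S,3S)-3-[(tert-butyldimethylsilyl)oxy]-3-(3,4-dimethoxyphenyl)-N-methoxy-N,2-dimethylpropanamide
Conditions: TBSOTf, 2,6-lutidine, CH2Cl2, −78 to 0 °C
Reagents that add atoms: tert-butyldimethylsilyl trifluoromethanesulfonate, CC(C)(C)[Si](C)(C)OS(=O)(=O)C(F)(F)F
Why: Silyl ether protection of the secondary benzylic alcohol masks the hydroxyl for the organometallic, radical and enolate steps that follow.

Step 4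
Reactants: 5 (2S,3S)-3-[(tert-butyldimethylsilyl)oxy]-3-(3,4-dimethoxyphenyl)-N-methoxy-N,2-dimethylpropanamide
Product: 6 (3S,4S)-4-[(tert-butyldimethylsilyl)oxy]-4-(3,4-dimethoxyphenyl)-3-methylbutan-2-one
Conditions: MeMgBr, THF, 0 °C
Reagents that add atoms: methylmagnesium bromide, C[Mg]Br
Why: Weinreb ketone synthesis, in which the chelated adduct stops at mono-addition and releases the ketone only on work-up, so over-addition and epimerization of the alpha-stereocentre are not expected.

Step 5
Reactants: 6 (3S,4S)-4-[(tert-butyldimethylsilyl)oxy]-4-(3,4-dimethoxyphenyl)-3-methylbutan-2-one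
Product: 7 (3S,4S)-4-[(tert-butyldimethylsilyl)oxy]-4-(3,4-dimethoxyphenyl)-3-methylbut-1-en-2-yl trifluoromethanesulfonate
Conditions: KHMDS, THF, −78 °C; then PhNTf2, −78 to 0 °C
Reagents that add atoms: N-phenylbis(trifluoromethanesulfonimide), O=S(=O)(N(c1ccccc1)S(=O)(=O)C(F)(F)F)C(F)(F)F
Why: Kinetic enol triflate formation, in which the bulky base deprotonates the methyl group and not the branched alpha-carbon, so the stereocentre and the beta-silyloxy group should stay untouched.

Step 6
Reactants: 8 4,4-dimethoxybutanenitrile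
Product: 9 4-methoxy-4-(phenylselanyl)butanenitrile (racemic)
Conditions: PhSeSiMe3 (1.0 equiv), TMSOTf (cat.), CH2Cl2, −78 °C
Reagents that add atoms: trimethyl(phenylselanyl)silane, C[Si](C)(C)[Se]c1ccccc1
Why: Lewis acid-catalysed acetal exchange, in which one methoxy group ionizes to an oxocarbenium ion that the silyl selenide captures, and one equivalent at low temperature should hold the reaction at the mixed O,Se-acetal.

Step 7
Reactants: 9 4-methoxy-4-(phenylselanyl)butanenitrile
Product: 10 4-methoxy-4-(phenylselanyl)butanal (racemic)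
Conditions: DIBAL-H, toluene, −78 °C; then aq. Rochelle salt
Reagents that add atoms: water, O
Why: Partial reduction of the nitrile, in which DIBAL-H adds once at −78 °C and the aluminium aldimine is hydrolysed on work-up, should leave the O,Se-acetal intact.

Step 8
Reactants: 7 (3S,4S)-4-[(tert-butyldimethylsilyl)oxy]-4-(3,4-dimethoxyphenyl)-3-methylbut-1-en-2-yl trifluoromethanesulfonate; 10 4-methoxy-4-(phenylselanyl)butanal
Product: 11 (1S,2R)-1-[(tert-butyldimethylsilyl)oxy]-1-(3,4-dimethoxyphenyl)-7-methoxy-2-methyl-3-methylidene-7-(phenylselanyl)heptan-4-ol (epimers at C4 and C7)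
Conditions: CrCl2, NiCl2 (cat.), DMF, 23 °C
Reagents that add atoms: none
Why: Nozaki–Hiyama–Kishi coupling joins the alkenyl triflate carbon to the aldehyde chemoselectively beside the silyl ether, aryl ethers and selenide; the new carbinol centre is oxidized away in step 9, and 11 is used without delay because a gamma-hydroxy O,Se-acetal is acid-sensitive.

Step 9
Reactants: 11 (1S,2R)-1-[(tert-butyldimethylsilyl)oxy]-1-(3,4-dimethoxyphenyl)-7-methoxy-2-methyl-3-methylidene-7-(phenylselanyl)heptan-4-ol
Product: 12 (1S,2R)-1-[(tert-butyldimethylsilyl)oxy]-1-(3,4-dimethoxyphenyl)-7-methoxy-2-methyl-3-methylidene-7-(phenylselanyl)heptan-4-one (epimers at C7)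
Conditions: MnO2, CH2Cl2, 23 °C
Reagents that add atoms: none
Why: Allylic alcohol oxidation with MnO2 under neutral heterogeneous conditions should give the 2-substituted enone without oxidizing the selenide or isomerizing the exocyclic alkene.

Step 10
Reactants: 12 (1S,2R)-1-[(tert-butyldimethylsilyl)oxy]-1-(3,4-dimethoxyphenyl)-7-methoxy-2-methyl-3-methylidene-7-(phenylselanyl)heptan-4-one
Product: 15 (2S,4R)-2-[(1S,2R)-1-[(tert-butyldimethylsilyl)oxy]-1-(3,4-dimethoxyphenyl)propan-2-yl]-4-methoxy-2-(prop-2-en-1-yl)cyclohexan-1-one, via alpha-methoxyalkyl radical 13 (not isolated), via ring alpha-keto radical 14 (not isolated)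
Conditions: allylSnBu3 (5 equiv), AIBN (cat.), PhH (0.01 M), 80 °C
Reagents that add atoms: allyltributylstannane, C=CC[Sn](CCCC)(CCCC)CCCC
Why: Bu3Sn• (AIBN-initiated, regenerated in every turnover) abstracts PhSe from either epimer of 12 to give one planar, nucleophilic alpha-methoxyalkyl radical 13 (C4, atom labels as in the target), which adds to the CH2 terminus (C5) of the electron-poor 2-substituted enone in a 6-endo-trig closure to form the tertiary, electrophilic alpha-keto radical 14 (C6); 14 is captured at C6 by allyltributylstannane with beta-scission of Bu3Sn• (SH2' allyl transfer). The closest known reaction types are tin-mediated radical conjugate (Giese-type) cyclization in tandem with Keck allylation, and the allylation of tertiary alpha-carbonyl radicals that flank a stereocentre. The 6-endo mode is expected over 5-exo because 5-exo attack would have to occur at the fully substituted alpha-carbon of the enone against the polarity of the radical and would give a primary radical. C4 is set in a chair-like transition state with the methoxy group pseudo-equatorial, the chain closing on the enone face that carries the C2' methyl group when C2'–H eclipses the carbonyl side (allylic 1,3-strain) and CH(OTBS)Ar shields the other face; C6 is set by the same conformational lock in 14, the stannane entering axially, anti to CH(OTBS)Ar and trans to the methoxy group, so both controls point to the isomer with allyl trans and side chain cis to OMe. The step needs ring closure to outrun direct allylation of 13, which the polarity mismatch between nucleophilic 13 and the stannane and the high dilution of 12 should secure, and it needs the selenide epimers to converge, which the planar radical ensures.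

Step 11
Reactants: 15 (2S,4R)-2-[(1S,2R)-1-[(tert-butyldimethylsilyl)oxy]-1-(3,4-dimethoxyphenyl)propan-2-yl]-4-methoxy-2-(prop-2-en-1-yl)cyclohexan-1-one
Product: 17 (4S,6S)-6-[(1S,2R)-1-[(tert-butyldimethylsilyl)oxy]-1-(3,4-dimethoxyphenyl)propan-2-yl]-4-methoxy-6-(prop-2-en-1-yl)cyclohex-2-en-1-one, via trimethylsilyl enol ether 16 (not isolated)
Conditions: LiHMDS, TMSCl, THF, −78 °C; then Pd(OAc)2, MeCN, 23 °C
Reagents that add atoms: none
Why: Saegusa–Ito oxidation, in which the ketone can enolize only toward its CH2 alpha-carbon (the other alpha-carbon is quaternary), so one silyl enol ether 16 forms and Pd(OAc)2 converts it to the enone while the allyl and gamma-methoxy groups should be spectators.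

Step 12
Reactants: 17 (4S,6S)-6-[(1S,2R)-1-[(tert-butyldimethylsilyl)oxy]-1-(3,4-dimethoxyphenyl)propan-2-yl]-4-methoxy-6-(prop-2-en-1-yl)cyclohex-2-en-1-one
Product: 18 (4S,6S)-6-[(1S,2R)-1-(3,4-dimethoxyphenyl)-1-hydroxypropan-2-yl]-4-methoxy-6-(prop-2-en-1-yl)cyclohex-2-en-1-one
Conditions: TBAF, AcOH, THF, 23 °C
Reagents that add atoms: none
Why: Fluoride-mediated desilylation buffered with AcOH should remove the silyl ether without base-induced damage to the gamma-methoxy enone and without touching any stereocentre.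

Compound list
1 | 3,4-dimethoxybenzaldehyde | COc1ccc(C=O)cc1OC | starting material
2 | (S)-4-benzyl-3-propanoyl-1,3-oxazolidin-2-one | CCC(=O)N1[C@@H](Cc2ccccc2)COC1=O | starting material
3 | (S)-4-benzyl-3-[(2S,3S)-3-(3,4-dimethoxyphenyl)-3-hydroxy-2-methylpropanoyl]-1,3-oxazolidin-2-one | O=C1OC[C@H](Cc2ccccc2)N1C(=O)[C@@H](C)[C@H](O)c3ccc(OC)c(OC)c3 | intermediate
4 | (2S,3S)-3-(3,4-dimethoxyphenyl)-3-hydroxy-N-methoxy-N,2-dimethylpropanamide | CON(C)C(=O)[C@@H](C)[C@H](O)c1ccc(OC)c(OC)c1 | intermediate
5 | (2S,3S)-3-[(tert-butyldimethylsilyl)oxy]-3-(3,4-dimethoxyphenyl)-N-methoxy-N,2-dimethylpropanamide | CON(C)C(=O)[C@@H](C)[C@H](O[Si](C)(C)C(C)(C)C)c1ccc(OC)c(OC)c1 | intermediate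
6 | (3S,4S)-4-[(tert-butyldimethylsilyl)oxy]-4-(3,4-dimethoxyphenyl)-3-methylbutan-2-one | CC(=O)[C@@H](C)[C@H](O[Si](C)(C)C(C)(C)C)c1ccc(OC)c(OC)c1 | intermediate
7 | (3S,4S)-4-[(tert-butyldimethylsilyl)oxy]-4-(3,4-dimethoxyphenyl)-3-methylbut-1-en-2-yl trifluoromethanesulfonate | C=C(OS(=O)(=O)C(F)(F)F)[C@@H](C)[C@H](O[Si](C)(C)C(C)(C)C)c1ccc(OC)c(OC)c1 | intermediate
8 | 4,4-dimethoxybutanenitrile | N#CCCC(OC)OC | starting material
9 | 4-methoxy-4-(phenylselanyl)butanenitrile (racemic) | N#CCCC(OC)[Se]c1ccccc1 | intermediate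
10 | 4-methoxy-4-(phenylselanyl)butanal (racemic) | O=CCCC(OC)[Se]c1ccccc1 | intermediate
11 | (1S,2R)-1-[(tert-butyldimethylsilyl)oxy]-1-(3,4-dimethoxyphenyl)-7-methoxy-2-methyl-3-methylidene-7-(phenylselanyl)heptan-4-ol (epimers at C4 and C7) | OC(CCC(OC)[Se]c1ccccc1)C(=C)[C@@H](C)[C@H](O[Si](C)(C)C(C)(C)C)c2ccc(OC)c(OC)c2 | intermediate
12 | (1S,2R)-1-[(tert-butyldimethylsilyl)oxy]-1-(3,4-dimethoxyphenyl)-7-methoxy-2-methyl-3-methylidene-7-(phenylselanyl)heptan-4-one (epimers at C7) | O=C(CCC(OC)[Se]c1ccccc1)C(=C)[C@@H](C)[C@H](O[Si](C)(C)C(C)(C)C)c2ccc(OC)c(OC)c2 | intermediate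
13 | (6R,7S)-7-[(tert-butyldimethylsilyl)oxy]-7-(3,4-dimethoxyphenyl)-1-methoxy-6-methyl-5-methylidene-4-oxoheptyl radical | CO[CH]CCC(=O)C(=C)[C@@H](C)[C@H](O[Si](C)(C)C(C)(C)C)c1ccc(OC)c(OC)c1 | intermediate
14 | (5R)-1-[(1S,2R)-1-[(tert-butyldimethylsilyl)oxy]-1-(3,4-dimethoxyphenyl)propan-2-yl]-5-methoxy-2-oxocyclohexyl radical | [C]1([C@@H](C)[C@H](O[Si](C)(C)C(C)(C)C)c2ccc(OC)c(OC)c2)C[C@H](OC)CCC1=O | intermediate
15 | (2S,4R)-2-[(1S,2R)-1-[(tert-butyldimethylsilyl)oxy]-1-(3,4-dimethoxyphenyl)propan-2-yl]-4-methoxy-2-(prop-2-en-1-yl)cyclohexan-1-one | C=CC[C@@]1([C@@H](C)[C@H](O[Si](C)(C)C(C)(C)C)c2ccc(OC)c(OC)c2)C[C@H](OC)CCC1=O | intermediate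
16 | {[(4R,6S)-6-[(1S,2R)-1-[(tert-butyldimethylsilyl)oxy]-1-(3,4-dimethoxyphenyl)propan-2-yl]-4-methoxy-6-(prop-2-en-1-yl)cyclohex-1-en-1-yl]oxy}trimethylsilane | C=CC[C@@]1([C@@H](C)[C@H](O[Si](C)(C)C(C)(C)C)c2ccc(OC)c(OC)c2)C[C@H](OC)CC=C1O[Si](C)(C)C | intermediate
17 | (4S,6S)-6-[(1S,2R)-1-[(tert-butyldimethylsilyl)oxy]-1-(3,4-dimethoxyphenyl)propan-2-yl]-4-methoxy-6-(prop-2-en-1-yl)cyclohex-2-en-1-one | C=CC[C@@]1([C@@H](C)[C@H](O[Si](C)(C)C(C)(C)C)c2ccc(OC)c(OC)c2)C[C@H](OC)C=CC1=O | intermediate
18 | (4S,6S)-6-[(1S,2R)-1-(3,4-dimethoxyphenyl)-1-hydroxypropan-2-yl]-4-methoxy-6-(prop-2-en-1-yl)cyclohex-2-en-1-one | C=CC[C@@]1([C@@H](C)[C@H](O)c2ccc(OC)c(OC)c2)C[C@H](OC)C=CC1=O | target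

Total steps: 12. Longest linear sequence: 10 steps (1–5, then 8–12); the selenide fragment is a 2-step branch (steps 6 and 7).

Steps most likely to fail

Step 10. What may go wrong: allyl transfer to the open-chain radical before ring closure, slow allyl transfer to the hindered ring radical, or poor facial selectivity in either bond formation; the methoxy-bearing centre is the less secure of the two. The fallback sets out from 12 and comes back at 15; it separates ring closure from quaternization and puts the quaternary centre under catalyst control. Slow addition of Bu3SnH and AIBN to 12 in PhH at 80 °C should close the same ring reductively to (4R)-2-[(1S,2R)-1-[(tert-butyldimethylsilyl)oxy]-1-(3,4-dimethoxyphenyl)propan-2-yl]-4-methoxycyclohexan-1-one F1 (C2 left unfixed; any C4 epimer would be removed here). Soft enolization (TMSCl, NaI, Et3N, MeCN) should give the more substituted trimethylsilyl enol ether F2. MeLi and then allyl chloroformate should give the allyl enol carbonate F3. Pd2(dba)3 with the enantiomer of t-BuPHOX that places allyl trans to the methoxy group (decarboxylative Tsuji allylation) should then give 15.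

Step 8. What may go wrong: slow activation of the alpha-branched alkenyl triflate, or loss of nickel activity through binding to selenium. The fallback sets out from 6 and comes back at 11 without passing through 7. Condensation of 6 with 2,4,6-triisopropylbenzenesulfonohydrazide should give the trisylhydrazone F4. n-BuLi (2 equiv, THF, −78 to 0 °C; Shapiro reaction, deprotonation at the methyl group and loss of sulfinate and nitrogen) should give the 2-lithioalkene F5, which is cooled to −78 °C and treated with aldehyde 10 to give 11.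

Step 11. What may go wrong: incomplete enol silylation of the ketone beside the quaternary carbon, or competing coordination and oxidation of the terminal allyl alkene by divalent palladium. The fallback sets out from 15 and comes back at 17. LDA and then PhSeBr at −78 °C should give the 6-(phenylselanyl) ketone F6, and H2O2 with pyridine at 0 °C should give 17 by selenoxide syn-elimination.

Further compounds
F1 | step 10 | (4R)-2-[(1S,2R)-1-[(tert-butyldimethylsilyl)oxy]-1-(3,4-dimethoxyphenyl)propan-2-yl]-4-methoxycyclohexan-1-one (epimers at C2) | C1([C@@H](C)[C@H](O[Si](C)(C)C(C)(C)C)c2ccc(OC)c(OC)c2)C[C@H](OC)CCC1=O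
F2 | step 10 | {[(4R)-2-[(1S,2R)-1-[(tert-butyldimethylsilyl)oxy]-1-(3,4-dimethoxyphenyl)propan-2-yl]-4-methoxycyclohex-1-en-1-yl]oxy}trimethylsilane | C[Si](C)(C)OC1=C([C@@H](C)[C@H](O[Si](C)(C)C(C)(C)C)c2ccc(OC)c(OC)c2)C[C@H](OC)CC1
F3 | step 10 | prop-2-en-1-yl (4R)-2-[(1S,2R)-1-[(tert-butyldimethylsilyl)oxy]-1-(3,4-dimethoxyphenyl)propan-2-yl]-4-methoxycyclohex-1-en-1-yl carbonate | C=CCOC(=O)OC1=C([C@@H](C)[C@H](O[Si](C)(C)C(C)(C)C)c2ccc(OC)c(OC)c2)C[C@H](OC)CC1
F4 | step 8 | N'-[(3R,4S)-4-[(tert-butyldimethylsilyl)oxy]-4-(3,4-dimethoxyphenyl)-3-methylbutan-2-ylidene]-2,4,6-tri(propan-2-yl)benzenesulfonohydrazide | CC(=NNS(=O)(=O)c1c(C(C)C)cc(C(C)C)cc1C(C)C)[C@@H](C)[C@H](O[Si](C)(C)C(C)(C)C)c2ccc(OC)c(OC)c2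
F5 | step 8 | [(3R,4S)-4-[(tert-butyldimethylsilyl)oxy]-4-(3,4-dimethoxyphenyl)-3-methylbut-1-en-2-yl]lithium | [Li]C(=C)[C@@H](C)[C@H](O[Si](C)(C)C(C)(C)C)c1ccc(OC)c(OC)c1
F6 | step 11 | (2S,4S)-2-[(1S,2R)-1-[(tert-butyldimethylsilyl)oxy]-1-(3,4-dimethoxyphenyl)propan-2-yl]-4-methoxy-6-(phenylselanyl)-2-(prop-2-en-1-yl)cyclohexan-1-one (epimers at C6) | C=CC[C@@]1([C@@H](C)[C@H](O[Si](C)(C)C(C)(C)C)c2ccc(OC)c(OC)c2)C[C@H](OC)CC([Se]c3ccccc3)C1=O
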